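I watch [starting material] in this flask and pay little attention to the clock.

starting material 0.083 M; gas 12 mM (held); time 12 d

    starting material + partner ⇌ product (K1 = 170 L mol⁻¹, k1 = 55 L mol⁻¹ h⁻¹)
    crystals ⇌ product, rate k2*(cs2 - [product]) while solid is left; crystals form when [product] > cs2 (cs2 = 8.2 mM, k2 = 11 h⁻¹)
    partner → decomposed reagent (k3 = 0.19 h⁻¹)
    gas ⇌ partner, rate k4*(csat - [partner]) (k4 = 3.0 h⁻¹, csat = 12 mM)

- amounts and yields of product count crystals too
- given per volume of solution although it is solid: crystals
- at the start none of partner is dissolved
- the reaction counts as stopped when no species that holds the starting material changes by six tenths of a point or more over the second half of the time
- run time (flask): 12 d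

- which holds at 12 d: what has brought the reaction to rest, or that it has not come to rest (forward and back rates have come level / all of the starting material has reacted / it is still moving)
- conversion of starting material at 12 d
- amount of product at 12 d, in percent of the starting material charged

I start with the balance of the partner, none of which is dissolved at the start. Once the first step stops drawing on it, uptake from the gas meets decomposition, and that puts [partner] at 11.3 mM. At that level the first step is pseudo-first-order in starting material, and I reckon a half-life of 1.12 h for its last approach to rest, much shorter than the 12 d allowed. The charge of 0.083 M exceeds the solubility, so I expect crystals, and while they stand dissolved [product] sits at 8.2 mM. Then I reckon that [starting material] comes to rest at 4.27 mM. I carry this forward as the resting level: the solubility divided by the equilibrium constant and [partner], valid while crystals stand. So I reckon a conversion of 94.9%, product with crystals counted at 94.9%, and for the end forward and back rates have come level.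

The forecast gives forward and back rates have come level, with conversion 94.85% and product 94.85%, and says that “the crystals pin dissolved product”.

The flask gives forward and back rates have come level, with conversion 94.9% and product 94.9%. Its starting material already reads 5.15% at 1.20 d, while decomposed reagent climbs to 0.612 M by 12.0 d. That is more than the 0.0787 M of partner the first step took net, and [partner] reads 0.0113 M at that time.

The charge of the neighbour flask, 0.021 M of starting material, still exceeds the resting level plus the solubility by 8.53 mM, so I keep 4.27 mM there, which is 20.3% of its charge. The neighbour flask reads 20.4% of starting material, crystals 40.6%, and conversion 79.6%.

(The rate constants come from no measurement; the result is computed.)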